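**Retrosynthetic overview**
1. The target comes from its di-O-methyl ether. The C3' CHO is installed by Rieche formylation and the C1' isovaleryl group by Friedel–Crafts acylation; a bromine holds C3' while C1' is acylated, which keeps the two sites apart.
2. The seven-membered ether ring comes from the aryl C4'–O bond, formed by intramolecular SNAr of the 2-endo alkoxide on an aryl fluoride. The C2–O bond is never broken.
3. The key C–C bond, C6–CH2Ar, comes from an intermolecular aldol of the C6 lithium enolate of a 2-endo-silyloxybornan-5-one with 2-fluoro-4,6-dimethoxybenzaldehyde. Dehydration and exo-face hydrogenation (sets C6) follow, then the C5 oxygen is deleted by Barton–McCombie reduction.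
4. The bornan-5-one comes from (+)-borneol, which supplies C1, C2 and C4, by remote CrO3 oxidation of its acetate. The aldehyde comes from 1-fluoro-3,5-dimethoxybenzene by Vilsmeier–Haack formylation.
5. Ring order: the bornane bicycle and the benzene ring are bought. The oxepine is the only ring closed (step 14).

**Assumption and conventions:** commercial natural (+)-borneol is taken as essentially enantiopure. Bornane numbering is used: C1 is the quaternary bridgehead, C2 bears O, and C7 is CMe2. Arene locants follow the target: C1' isovaleryl, C2' OH, C3' CHO, C4' O-bornyl, C5' CH2, C6' OH. TBS is tert-butyldimethylsilyl.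

**Step 1**
Reactants: 1 (+)-borneol [(1R,2S,4R)-bornan-2-endo-ol]
Product: 2 (+)-bornyl acetate [(1R,2S,4R)-bornan-2-endo-yl acetate]
Conditions: Ac2O, pyridine, DMAP (cat.), rt
Reagents that add atoms: acetic anhydride CC(=O)OC(C)=O
Why: This DMAP-catalysed O-acetylation reacts at oxygen only, so C1, C2 and C4 are carried over unchanged.

**Step 2**
Reactants: 2 (+)-bornyl acetate
Product: 3 (1R,2S,4R)-5-oxobornan-2-endo-yl acetate
Conditions: CrO3 (4 equiv), AcOH–Ac2O, 80 °C; minor 6-oxo isomer removed by chromatography/crystallisation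
Reagents that add atoms: chromium trioxide O=[Cr](=O)=O
Why: In this classical remote Cr(VI) methylene C–H oxidation of bornyl acetate, the acetoxy group deactivates C3 and, together with quaternary C1, shields C6, so the remote C5 methylene is oxidised preferentially without touching a stereocentre.

**Step 3**
Reactants: 3 (1R,2S,4R)-5-oxobornan-2-endo-yl acetate
Product: 4 (1R,2S,4R)-2-endo-hydroxybornan-5-one
Conditions: KOH, MeOH–H2O, reflux
Reagents that add atoms: none
Why: Saponification by acyl–oxygen cleavage keeps the C2–O bond, and the γ-hydroxy ketone has no retro-aldol pathway and no epimerisable centre.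

**Step 4**
Reactants: 4 (1R,2S,4R)-2-endo-hydroxybornan-5-one
Product: 5 (1R,2S,4R)-2-endo-(TBS-oxy)bornan-5-one
Conditions: TBSCl, imidazole, DMAP (cat.), DMF, 50 °C
Reagents that add atoms: tert-butyldimethylsilyl chloride CC(C)(C)[Si](C)(C)Cl
Why: This silyl ether protection removes the acidic OH (and the enolisable acetate) before enolate chemistry, and imidazole conditions do not silylate the ketone.

**Step 5**
Reactants: 6 1-fluoro-3,5-dimethoxybenzene
Product: 8 2-fluoro-4,6-dimethoxybenzaldehyde, via aryl iminium chloride 7 (not isolated)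
Conditions: POCl3, DMF, 0 → 60 °C; then ice–H2O
Reagents that add atoms: N,N-dimethylformamide CN(C)C=O; water O
Why: The Vilsmeier–Haack formylation attacks the position para to one OMe and ortho to the other (next to the small F) rather than the site squeezed between two OMe groups.

**Step 6**
Reactants: 5 (1R,2S,4R)-2-endo-(TBS-oxy)bornan-5-one; 8 2-fluoro-4,6-dimethoxybenzaldehyde
Product: 10 6-[(2-fluoro-4,6-dimethoxyphenyl)(hydroxy)methyl]-2-endo-(TBS-oxy)bornan-5-one (diastereomer mixture at C6 and the carbinol carbon), via lithium enolate 9 (not isolated)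
Conditions: LDA (1.1 equiv), THF, −78 °C; then 8, −78 °C; AcOH quench at −78 °C
Reagents that add atoms: none
Why: In this directed crossed aldol addition C4 is a bridgehead, so 5 can enolise only toward C6, and 8 cannot enolise, so the single C6–benzylic C bond forms; both new stereocentres are erased in step 7.

**Step 7**
Reactants: 10 aldol adduct
Product: 12 6-(2-fluoro-4,6-dimethoxybenzylidene)-2-endo-(TBS-oxy)bornan-5-one (E/Z mixture), via benzylic mesylate 11 (not isolated)
Conditions: MsCl, Et3N, CH2Cl2, 0 °C; then DBU, rt → 40 °C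
Reagents that add atoms: none
Why: Mesylation followed by E1cB elimination completes the aldol condensation; the electron-rich benzylic mesylate leaves easily, the C6–H is acidic, and the alkene geometry is irrelevant because the alkene is reduced next.

**Step 8**
Reactants: 12 benzylidene ketone
Product: 13 (1R,2S,4R,6S)-6-endo-(2-fluoro-4,6-dimethoxybenzyl)-2-endo-(TBS-oxy)bornan-5-one
Conditions: H2 (4 atm), 10% Pd/C, EtOAc, rt
Reagents that add atoms: none
Why: In this heterogeneous catalytic hydrogenation the concave endo face of the exocyclic C6=C bond is closed by the 2-endo-OTBS group, so hydrogen reaches C6 from the exo face and the benzyl group ends up endo (6S); the neutral medium prevents epimerisation, and Ar–F, ketone and silyl ether are inert.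

**Step 9**
Reactants: 13 6-endo-benzyl ketone
Product: 14 6-endo-(2-fluoro-4,6-dimethoxybenzyl)-2-endo-(TBS-oxy)bornan-5-ol (C5 epimers)
Conditions: LiAlH4, Et2O, 0 °C; then H2O/aq NaOH work-up
Reagents that add atoms: none
Why: This hydride reduction is fast and non-enolising, so C6 is not epimerised, and the C5 carbinol configuration does not matter because C5 becomes CH2 in step 11.

**Step 10**
Reactants: 14 C5 alcohol
Product: 16 O-[6-endo-(2-fluoro-4,6-dimethoxybenzyl)-2-endo-(TBS-oxy)bornan-5-yl] S-methyl dithiocarbonate, via sodium xanthate 15 (not isolated)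
Conditions: NaH, THF, 0 °C; CS2; then MeI, rt
Reagents that add atoms: carbon disulfide S=C=S; iodomethane CI
Why: In this xanthate formation the small linear CS2 traps even hindered bornyl-type alkoxides at or below rt, far faster than any attack on the unactivated aryl fluoride.

**Step 11**
Reactants: 16 S-methyl xanthate
Product: 17 (1R,2S,4R,6S)-6-endo-(2-fluoro-4,6-dimethoxybenzyl)-2-endo-(TBS-oxy)bornane
Conditions: Bu3SnH, AIBN (cat.), toluene, 90 °C
Reagents that add atoms: none
Why: In the Barton–McCombie deoxygenation the secondary C5 radical simply abstracts H from the stannane, there is no ionic Wagner–Meerwein pathway, and C6, Ar–F and OTBS are untouched.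

**Step 12**
Reactants: 17 deoxygenated silyl ether
Product: 18 (1R,2S,4R,6S)-6-endo-(3-bromo-2-fluoro-4,6-dimethoxybenzyl)-2-endo-(TBS-oxy)bornane
Conditions: NBS (1.0 equiv), MeCN, 0 °C, dark
Reagents that add atoms: N-bromosuccinimide O=C1CCC(=O)N1Br
Why: This electrophilic aromatic bromination goes to C3' (para to 6'-OMe, ortho to 2'-OMe, next to small F, as in 3-fluoroanisole giving 4-bromo-3-fluoroanisole) and not to C1' between two OMe groups, so it marks the future CHO site and inductively activates the C–F bond.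

**Step 13**
Reactants: 18 aryl bromide silyl ether
Product: 19 (1R,2S,4R,6S)-6-endo-(3-bromo-2-fluoro-4,6-dimethoxybenzyl)bornan-2-endo-ol
Conditions: 48% aq HF, MeCN, rt → 40 °C
Reagents that add atoms: none
Why: Fluoride-driven desilylation cleaves only the Si–O bond, so the C2 configuration and the aryl halides persist.

**Step 14**
Reactants: 19 fluoro alcohol
Product: 21 bridged ether (2-endo-O bonded to C4' and 6-endo-CH2 bonded to C5' of a 3'-bromo-2',6'-dimethoxybenzene ring), via potassium alkoxide 20 (not isolated)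
Conditions: KHMDS (1.3 equiv), THF–DMPU (4:1), 65 °C
Reagents that add atoms: none
Why: In this intramolecular SNAr (addition–elimination) the endo,endo arrangement holds the only nucleophile, the C2 alkoxide, against a C–F carbon activated by ortho-Br and two meta-OMe groups; no enolisable carbonyl competes, and C2 is retained because its C–O bond is not involved.

**Step 15**
Reactants: 21 bridged bromo ether
Product: 22 1'-(3-methylbutanoyl) derivative of 21
Conditions: isovaleryl chloride, SnCl4, CH2Cl2, −20 → 0 °C; aq work-up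
Reagents that add atoms: isovaleryl chloride CC(C)CC(=O)Cl
Why: In this Friedel–Crafts acylation C1' is the only ring C–H (C3' is blocked by Br) and is ortho, ortho and para to three alkoxy groups, so the regiochemistry is unambiguous under a mild Lewis acid that does not cleave the ethers.

**Step 16**
Reactants: 22 bromo ketone
Product: 23 3'-unsubstituted 1'-isovaleryl-2',6'-dimethoxy bridged ether
Conditions: H2 (1 atm), 10% Pd/C, NaOAc, MeOH–EtOAc, rt
Reagents that add atoms: none
Why: Catalytic hydrogenolysis removes the blocking aryl bromide, while the twisted, di-ortho-substituted aryl ketone is not reduced at 1 atm and NaOAc takes up the HBr.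

**Step 17**
Reactants: 23 debrominated ketone
Product: 25 di-O-methyl ether of the target (3'-CHO, 1'-isovaleryl, 2',6'-di-OMe), via alpha-chloro ether 24 (not isolated)
Conditions: Cl2CHOMe, TiCl4, CH2Cl2, −78 → −20 °C; then ice–H2O
Reagents that add atoms: dichloromethyl methyl ether COC(Cl)Cl; water O
Why: In the Rieche formylation the small, powerful electrophile attacks the sole remaining ring C–H (C3'), which is still activated by three alkoxy groups because the flanked ketone is twisted out of conjugation.

**Step 18**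
Reactants: 25 di-O-methyl ether
Product: 27 target CNP0246493.1, via bis(dichloroboryl) ether 26 (not isolated)
Conditions: BCl3 (2.5 equiv), CH2Cl2, −78 → 0 °C; then H2O
Reagents that add atoms: none
Why: In this chelation-controlled BCl3 demethylation each OMe pairs with its own ortho carbonyl (2'-OMe with CHO, 6'-OMe with the ketone) and loses methyl by SN2. The bornyl ether oxygen is a weakly basic vinylogous ester oxygen on an endo, neopentyl-type carbon that cannot react by SN2 and gets no anchimeric assistance toward ionisation at or below 0 °C, so it and all stereocentres survive.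

**Compound list**
1 | (+)-borneol, (1R,2S,4R) | C1C[C@@H]2C[C@H](O)[C@@]1(C)C2(C)C | starting material
2 | (+)-bornyl acetate | C1C[C@@H]2C[C@H](OC(C)=O)[C@@]1(C)C2(C)C | intermediate
3 | (1R,2S,4R)-5-oxobornan-2-endo-yl acetate | C1C(=O)[C@@H]2C[C@H](OC(C)=O)[C@@]1(C)C2(C)C | intermediate
4 | (1R,2S,4R)-2-endo-hydroxybornan-5-one | C1C(=O)[C@@H]2C[C@H](O)[C@@]1(C)C2(C)C | intermediate
5 | (1R,2S,4R)-2-endo-(TBS-oxy)bornan-5-one | C1C(=O)[C@@H]2C[C@H](O[Si](C)(C)C(C)(C)C)[C@@]1(C)C2(C)C | intermediate
6 | 1-fluoro-3,5-dimethoxybenzene | COc1cc(F)cc(OC)c1 | starting material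
7 | aryl iminium chloride (not isolated) | COc1cc(F)c(C=[N+](C)C)c(OC)c1.[Cl-] | intermediate
8 | 2-fluoro-4,6-dimethoxybenzaldehyde | COc1cc(F)c(C=O)c(OC)c1 | intermediate
9 | lithium C5(O)=C6 enolate of 5 (not isolated) | C1=C(O[Li])[C@@H]2C[C@H](O[Si](C)(C)C(C)(C)C)[C@@]1(C)C2(C)C | intermediate
10 | aldol adduct (mixture at C6 and carbinol C) | COc1cc(F)c(C(O)C2C(=O)[C@@H]3C[C@H](O[Si](C)(C)C(C)(C)C)[C@@]2(C)C3(C)C)c(OC)c1 | intermediate
11 | benzylic mesylate of 10 (not isolated) | COc1cc(F)c(C(OS(C)(=O)=O)C2C(=O)[C@@H]3C[C@H](O[Si](C)(C)C(C)(C)C)[C@@]2(C)C3(C)C)c(OC)c1 | intermediate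
12 | 6-benzylidene ketone (E/Z mixture) | COc1cc(F)c(C=C2C(=O)[C@@H]3C[C@H](O[Si](C)(C)C(C)(C)C)[C@@]2(C)C3(C)C)c(OC)c1 | intermediate
13 | (1R,2S,4R,6S)-6-endo-benzyl ketone | COc1cc(F)c(C[C@@H]2C(=O)[C@@H]3C[C@H](O[Si](C)(C)C(C)(C)C)[C@@]2(C)C3(C)C)c(OC)c1 | intermediate
14 | C5 alcohol (C5 epimers) | COc1cc(F)c(C[C@@H]2C(O)[C@@H]3C[C@H](O[Si](C)(C)C(C)(C)C)[C@@]2(C)C3(C)C)c(OC)c1 | intermediate
15 | sodium xanthate of 14 (not isolated) | COc1cc(F)c(C[C@@H]2C(OC(=S)[S-])[C@@H]3C[C@H](O[Si](C)(C)C(C)(C)C)[C@@]2(C)C3(C)C)c(OC)c1.[Na+] | intermediate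
16 | S-methyl xanthate of 14 | COc1cc(F)c(C[C@@H]2C(OC(=S)SC)[C@@H]3C[C@H](O[Si](C)(C)C(C)(C)C)[C@@]2(C)C3(C)C)c(OC)c1 | intermediate
17 | (1R,2S,4R,6S)-6-endo-(2-fluoro-4,6-dimethoxybenzyl)-2-endo-(TBS-oxy)bornane | COc1cc(F)c(C[C@@H]2C[C@@H]3C[C@H](O[Si](C)(C)C(C)(C)C)[C@@]2(C)C3(C)C)c(OC)c1 | intermediate
18 | 3'-bromo derivative of 17 | COc1cc(OC)c(C[C@@H]2C[C@@H]3C[C@H](O[Si](C)(C)C(C)(C)C)[C@@]2(C)C3(C)C)c(F)c1Br | intermediate
19 | 6-endo-(3-bromo-2-fluoro-4,6-dimethoxybenzyl)bornan-2-endo-ol | COc1cc(OC)c(C[C@@H]2C[C@@H]3C[C@H](O)[C@@]2(C)C3(C)C)c(F)c1Br | intermediate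
20 | potassium alkoxide of 19 (not isolated) | COc1cc(OC)c(C[C@@H]2C[C@@H]3C[C@H]([O-])[C@@]2(C)C3(C)C)c(F)c1Br.[K+] | intermediate
21 | bridged 3'-bromo-2',6'-dimethoxy ether | COc1cc(OC)c2C[C@@H]3C[C@@H]4C[C@H](Oc2c1Br)[C@@]3(C)C4(C)C | intermediate
22 | 1'-isovaleryl-3'-bromo bridged ether | COc1c(C(=O)CC(C)C)c(OC)c2C[C@@H]3C[C@@H]4C[C@H](Oc2c1Br)[C@@]3(C)C4(C)C | intermediate
23 | 1'-isovaleryl bridged ether (3'-H) | COc1c(C(=O)CC(C)C)c(OC)c2C[C@@H]3C[C@@H]4C[C@H](Oc2c1)[C@@]3(C)C4(C)C | intermediate
24 | aryl(chloro)methyl methyl ether (not isolated) | COc1c(C(=O)CC(C)C)c(OC)c2C[C@@H]3C[C@@H]4C[C@H](Oc2c1C(Cl)OC)[C@@]3(C)C4(C)C | intermediate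
25 | di-O-methyl ether of the target | COc1c(C(=O)CC(C)C)c(OC)c2C[C@@H]3C[C@@H]4C[C@H](Oc2c1C=O)[C@@]3(C)C4(C)C | intermediate
26 | bis(dichloroboryl) ether (not isolated) | ClB(Cl)Oc1c(C(=O)CC(C)C)c(OB(Cl)Cl)c2C[C@@H]3C[C@@H]4C[C@H](Oc2c1C=O)[C@@]3(C)C4(C)C | intermediate
27 | CNP0246493.1, bornane (1R,2S,4R,6S) | CC(C)CC(=O)c1c(O)c(C=O)c2c(c1O)C[C@@H]1C[C@@H]3C[C@H](O2)[C@@]1(C)C3(C)C | target

**Totals**
Total steps: 18. Longest linear sequence: 17 (steps 1–4 and 6–18; step 5 is the side branch).

**Three steps most likely to fail**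

**Step 6 (aldol at the neopentyl-type C6 with a hindered, electron-rich aldehyde).** The lithium aldolate may revert.
- The fallback sets out from 5 and 8 and comes back at 12. It replaces the reversible basic aldol by an irreversible Lewis-acid Mukaiyama-type aldol.
- Enolate 9 made from 5 is trapped with TMSCl as the trimethylsilyl enol ether F1.
- Aldehyde 8 is turned with HC(OMe)3 and catalytic TsOH into its dimethyl acetal F2.
- Catalytic TMSOTf in CH2Cl2 at −78 °C joins the two through the aryl-stabilised oxocarbenium ion to the β-methoxy ketone F3.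
- DBU then expels methanol to give enone 12.

**Step 8 (slow hydrogenation of a crowded alkene, or the wrong face).**
- The fallback sets out from 12 and comes back at 13. It sets C6 by kinetic protonation instead of surface delivery of hydrogen.
- Rh-catalysed 1,4-hydrosilylation of the fixed s-cis enone (Et3SiH, RhCl(PPh3)3, toluene, 60 °C) gives the triethylsilyl enol ether F4.
- F4 is cleaved with TBAF/AcOH in THF at −78 °C. As in camphor, where the exo α-hydrogen exchanges far faster than the endo one, the proton enters C6 from the exo face, here reinforced by the endo OTBS group. This gives 13, which goes directly into step 9.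

**Step 14 (SNAr on an only weakly activated aryl fluoride).**
- The fallback sets out from 18 and comes back at 25. It uses the bromine to install the final aldehyde first, as a true SNAr activator.
- Br–Li exchange (n-BuLi, THF, −78 °C) gives the aryllithium F5.
- F5 is quenched cold with DMF to give the fluoro aldehyde F6.
- Aqueous HF in MeCN frees the hydroxy aldehyde F7.
- Cs2CO3 in DMF at 60–80 °C closes the ring ortho to the formyl group to give the bridged aldehyde F8.
- Friedel–Crafts acylation of the only free ring position (isovaleryl chloride, TiCl4, CH2Cl2, 0 °C) gives 25, so steps 15–17 are skipped.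

**Further compounds**
F1 | step 6 | trimethylsilyl enol ether of 5 | C1=C(O[Si](C)(C)C)[C@@H]2C[C@H](O[Si](C)(C)C(C)(C)C)[C@@]1(C)C2(C)C
F2 | step 6 | 2-fluoro-4,6-dimethoxybenzaldehyde dimethyl acetal | COc1cc(F)c(C(OC)OC)c(OC)c1
F3 | step 6 | β-methoxy ketone (mixture at C6 and the ether carbon) | COc1cc(F)c(C(OC)C2C(=O)[C@@H]3C[C@H](O[Si](C)(C)C(C)(C)C)[C@@]2(C)C3(C)C)c(OC)c1
F4 | step 8 | triethylsilyl enol ether (C5=C6) of 13 | COc1cc(F)c(CC2=C(O[Si](CC)(CC)CC)[C@@H]3C[C@H](O[Si](C)(C)C(C)(C)C)[C@@]2(C)C3(C)C)c(OC)c1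
F5 | step 14 | 3'-lithio derivative of 17 | COc1cc(OC)c(C[C@@H]2C[C@@H]3C[C@H](O[Si](C)(C)C(C)(C)C)[C@@]2(C)C3(C)C)c(F)c1[Li]
F6 | step 14 | 3'-formyl derivative of 17 | COc1cc(OC)c(C[C@@H]2C[C@@H]3C[C@H](O[Si](C)(C)C(C)(C)C)[C@@]2(C)C3(C)C)c(F)c1C=O
F7 | step 14 | 6-endo-(2-fluoro-3-formyl-4,6-dimethoxybenzyl)bornan-2-endo-ol | COc1cc(OC)c(C[C@@H]2C[C@@H]3C[C@H](O)[C@@]2(C)C3(C)C)c(F)c1C=O
F8 | step 14 | bridged 3'-formyl-2',6'-dimethoxy ether | COc1cc(OC)c2C[C@@H]3C[C@@H]4C[C@H](Oc2c1C=O)[C@@]3(C)C4(C)C
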